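**Plan**

1. Target numbering (secoaromadendrane): ring A = cyclopropane C6–C7–C11 (C12 = CH2OAc, C13 = ether CH2); ring B = cycloheptane C1/C5–C10 (C14 = methyl on C10); ring C = dihydropyran O–C2–C1–C5–C4=C3; ring D = oxepane C13–O–C15–C4–C5–C6–C11.
2. Retrosynthesis: remove both acetates; cut O–C15 and C4–C15 of ring D (C15 = formaldehyde). Ring C is the cyclic form of a 1,5-dialdehyde whose ends are the acetal carbon C2 and the enol-ether carbon C3, i.e. the retro-aldol product of a 2-formylcyclobutanol, so O–C2 is cut and C2–C4 re-formed to give the four-membered ring C2/C1/C5/C4.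
3. Further cuts: C3–C4 (formyl equivalent); C1–C2 and C5–C4 together ([2+2] of dichloroketene with a C1=C5 alkene); the C10 carbinol and C1=C5 alkene back to a C1–C10 epoxide and a C1=C10 alkene; C10–C14 (coupling of an enol triflate); C6–C11 and C7–C11 (cyclopropanation of 4-cyclohepten-1-one).
4. Forward: ring A is fused to ring B (step 1), a cyclobutanone is fused to ring B (step 9), ring C arises from it by a two-atom ring expansion (step 13), ring D closes last (step 14), then acetylation.
5. Stereochemistry: absolute configuration from enantiotopic deprotonation of the meso ketone by a homochiral lithium amide; the endo CH2O arm of ring A then blocks one face of ring B, so epoxidation (C10) and ketene cycloaddition (C1, C5) occur anti to ring A; C11 is fixed because only the endo arm reaches C15; C2 is set at acetylation of the equilibrating lactol.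

Key step: step 13

Remark 1: locants in the text are those of the target; 16, 17, 18 and 22 are epimer mixtures at C4 and/or C2 and 20 and 23 are anomer mixtures (these centers are left open in the SMILES), because steps 13 to 15 erase or re-set them.
Remark 2: the (R,R)-amide is assumed to give the enantiomer of 4 that is drawn; if the sense is the opposite, the (S,S)-amide is used.
Remark 3: lactol 20 and dialdehyde 19 are ring–chain tautomers of one another; 19 is generated in step 13, and in step 14 it is only the reacting form of the reactant 20.

**Route**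

Step 1
Reactants: 1 4-cyclohepten-1-one; 2 dimethyl diazomalonate
Product: 3 dimethyl (1R,7S)-4-oxobicyclo[5.1.0]octane-8,8-dicarboxylate (meso)
Conditions: Rh2(OAc)4 (1 mol%), 1 (3 equiv), CH2Cl2, 40 °C, slow addition of 2
Reagents that add atoms: none
Why: The rhodium carbenoid of the acceptor/acceptor diazo compound should add to the only C=C bond (cyclopropanation) faster than to the ketone oxygen, and because 1 has a mirror plane through C10 and the alkene midpoint either face gives the same cis-fused meso product, so C6 and C7 need no control here.

Step 2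
Reactants: 3
Product: 4 enol triflate (C10–OTf and C1=C10)
Conditions: (R,R)-bis(1-phenylethyl)amine, n-BuLi, LiCl, THF, −78 °C; then PhNTf2, −78 → 0 °C
Reagents that add atoms: N-phenylbis(trifluoromethanesulfonimide), O=S(=O)(N(c1ccccc1)S(=O)(=O)C(F)(F)F)C(F)(F)F
Why: Enantioselective deprotonation of a meso ketone by a homochiral lithium amide (asymmetric desymmetrisation) should remove one of the two enantiotopic α-methylene protons, which fixes the absolute configuration of C6 and C7 relative to the new C1=C10 enolate, and O-sulfonylation of the lithium enolate then gives the enol triflate without touching the non-enolisable malonate esters.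

Step 3
Reactants: 4
Product: 5 dimethyl 4-methylbicyclo[5.1.0]oct-3-ene-8,8-dicarboxylate
Conditions: MeMgBr, Fe(acac)3 (5 mol%), THF–NMP, −30 °C
Reagents that add atoms: methylmagnesium bromide, C[Mg]Br
Why: Iron-catalysed cross-coupling of an alkenyl triflate with a methyl Grignard reagent should be much faster at −30 °C than Grignard addition to the hindered malonate esters and installs C14 with the double bond kept at C1=C10 (no stereocenter is formed).

Step 4
Reactants: 5
Product: 6 (4-methylbicyclo[5.1.0]oct-3-ene-8,8-diyl)dimethanol
Conditions: LiAlH4, THF, 0 °C → rt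
Reagents that add atoms: none
Why: LiAlH4 reduces both esters to the 1,1-bis(hydroxymethyl)cyclopropane (ester reduction), which also removes the acceptor activation that would let a selenolate open ring A in step 7, while the trisubstituted alkene is inert.

Step 5
Reactants: 6
Product: 7 bis(triethylsilyl) ether of 6
Conditions: Et3SiCl, imidazole, DMF, 0 °C
Reagents that add atoms: chlorotriethylsilane, CC[Si](CC)(CC)Cl
Why: Silylation of both primary alcohols (silyl ether formation) prevents hydroxyl-directed syn epoxidation and epoxide opening by the endo arm and turns that arm into a bulky shield over the syn face of ring B.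

Step 6
Reactants: 7
Product: 8 C1–C10 epoxide (oxygen anti to ring A)
Conditions: mCPBA, NaHCO3, CH2Cl2, 0 °C
Reagents that add atoms: 3-chloroperbenzoic acid, OOC(=O)c1cccc(Cl)c1
Why: Peracid epoxidation (Prilezhaev reaction) of the trisubstituted C1=C10 alkene should occur from the face of ring B opposite to ring A, whose endo CH2OSiEt3 group covers the syn face as the gem-dimethyl group does in 3-carene, which places the oxygen at C10 and C1 anti to the cyclopropane as the target requires.

Step 7
Reactants: 8
Product: 11 tertiary allylic alcohol (C10–OH anti to ring A and C1=C5), via hydroxy selenide 9 (not isolated), via selenoxide 10 (not isolated)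
Conditions: (PhSe)2, NaBH4, EtOH, 60 °C; then 30% H2O2, THF, 0 °C → rt
Reagents that add atoms: none
Why: Phenylselenolate should open the epoxide by SN2 attack at the less substituted C1 (the C10–O bond is untouched), and the selenoxide formed with H2O2 can only undergo syn-elimination toward C5 because C10 carries no hydrogen, so the sequence (selenide opening and selenoxide elimination) gives the C1=C5 alkene and the tertiary C10 alcohol with its oxygen still anti to ring A.

Step 8
Reactants: 11
Product: 12 tris(triethylsilyl) ether
Conditions: Et3SiOTf, 2,6-lutidine, CH2Cl2, −78 → 0 °C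
Reagents that add atoms: triethylsilyl trifluoromethanesulfonate, CC[Si](CC)(CC)OS(=O)(=O)C(F)(F)F
Why: A silyl triflate with a hindered base should silylate the tertiary allylic alcohol at low temperature without ionising it (silyl ether formation), which is needed because the acid chloride and the ketene of the next step would acylate a free hydroxyl.

Step 9
Reactants: 12
Product: 13 dichlorocyclobutanone (C2=O on C1 and CCl2 on C5)
Conditions: Cl3CCOCl, Zn–Cu couple, POCl3, Et2O, rt → 35 °C
Reagents that add atoms: trichloroacetyl chloride, ClC(=O)C(Cl)(Cl)Cl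
Why: Dichloroketene made by zinc dechlorination of the acid chloride should undergo thermal [2+2] cycloaddition to the cis C1=C5 alkene with its carbonyl carbon on C1 and its CCl2 carbon on C5, because the positive charge developing at C5 is stabilised by the adjacent cyclopropane and the bulkier CCl2 end avoids the quaternary C10, and from the face anti to ring A, whose endo arm lies over the syn face, which sets C1 and C5 cis to each other and trans to the cyclopropane.

Step 10
Reactants: 13
Product: 14 cyclobutanone
Conditions: Zn dust, NH4Cl, MeOH, rt
Reagents that add atoms: none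
Why: Zinc should reduce both C–Cl bonds next to the carbonyl through zinc enolates that the ammonium salt protonates (reductive dehalogenation), leaving the strained ketone and the silyl ethers intact.

Step 11
Reactants: 14
Product: 16 keto acetal (CH(OMe)2 on C4), via silyl enol ether 15 (not isolated)
Conditions: LiN(i-Pr)2 (commercial solution), Me3SiCl, THF, −78 °C; then HC(OMe)3, Me3SiOTf (10 mol%), CH2Cl2, −78 °C
Reagents that add atoms: trimethyl orthoformate, COC(OC)OC
Why: Kinetic deprotonation with in-situ silylation should take place at the only α-CH2 (C4) and not at the hindered ring-fusion methine C1, and the silyl enol ether then adds to the dimethoxycarbenium ion from the orthoformate (Mukaiyama-type addition to an acetal), which attaches C3 as a masked formyl group; the configuration of C4 is not controlled and need not be.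

Step 12
Reactants: 16
Product: 17 cyclobutanol acetal
Conditions: NaBH4, MeOH, 0 °C
Reagents that add atoms: none
Why: Borohydride reduction of the cyclobutanone (hydride reduction) gives the carbinol that is the donor of the aldol retron; both C2 epimers may form and both are used because C2 is re-set later.

Step 13
Reactants: 17
Product: 20 lactol (rings A B C), via formyl cyclobutanol 18 (not isolated), via dialdehyde 19 (not isolated)
Conditions: 1 M HCl (aq.), THF, 0 °C → rt; then NaHCO3 (aq.) to pH 8
Reagents that add atoms: water, O
Why: Aqueous acid removes the three silyl ethers and hydrolyses the dimethyl acetal, and the 2-formylcyclobutanol 18 so formed is an aldol across the C2–C4 bond, which therefore breaks by retro-aldol reaction with release of four-ring strain to give 1,5-dialdehyde 19, whose C3 enol oxygen adds to the C2 aldehyde to give lactol 20. The closest known reaction type is the fragmentation half of the de Mayo reaction (cyclobutanol photoadduct to 1,5-dicarbonyl compound) and the ring expansion of donor–acceptor cyclobutanes to 2-oxygenated dihydropyrans. Ring C closes by 6-exo-trig addition of the enol oxygen to the formyl carbon, so the four-membered ring C2/C1/C5/C4 has grown by two atoms, C3 and its oxygen. C1 and C5 are not touched and keep the cis relation set by the cycloaddition, C4 becomes sp2 and the carbinol carbon becomes the hemiacetal C2, whose anomers equilibrate, so all four diastereomers of 17 converge on one lactol. The step needs cleavage of C2–C4 only and enolisation of the C3 aldehyde toward C4 only, which is secured because C2–C4 is the one bond flanked by a hydroxyl and a formyl group and because the alternative enol ether C2=C1 would put a double bond at the ring fusion next to the quaternary C10. Short contact and a final pH of 8 are chosen so that the open form 19, a β-hydroxy aldehyde with respect to C10, closes to 20 before it can open ring B by retro-aldol reaction or epimerise at C1.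

Step 14
Reactants: 20 lactol (rings A B C)
Product: 23 oxepane lactol (rings A B C D), via methylene dialdehyde 21 (not isolated), via oxepane dialdehyde 22 (not isolated)
Conditions: 37% aq. HCHO, pyrrolidine (20 mol%), EtCO2H (20 mol%), i-PrOH, 45 °C
Reagents that add atoms: formaldehyde, C=O
Why: Proposed new method: lactol 20 is a cyclic hemiacetal that stays in ring–chain equilibrium with its open 1,5-dialdehyde tautomer (the form numbered 19), in which only the C3 aldehyde has an α-methylene group (C4), so pyrrolidine catalysis should convert this reacting form with formaldehyde by Mannich condensation and β-elimination into the 2-methylene aldehyde 21, whose iminium ion is then attacked at C15 by the C13 hydroxyl, the only nucleophile held over C15 by the cis cyclopropane, in a 7-endo-trig oxa-Michael addition that closes ring D and gives 22, which re-closes ring C through its C3 enol; the adduct of the tertiary C10 hydroxyl cannot form the enol-ether lactol (bridgehead double bond) and reverts, so the equilibria should funnel into 23, and C11 becomes a stereocenter only through the choice of the endo arm; the closest known reaction types are the amine-catalysed α-methylenation of aldehydes with aqueous formaldehyde and the iminium-catalysed intramolecular oxa-Michael addition of alcohols to enals.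

Step 15
Reactants: 23
Product: 24 target diacetate (CNP0250836.3)
Conditions: Ac2O, pyridine, CH2Cl2, 0 °C → rt
Reagents that add atoms: acetic anhydride, CC(=O)OC(C)=O
Why: Acylation with acetic anhydride and pyridine should esterify the primary C12 alcohol and the anomeric hydroxyl while the tertiary C10 alcohol does not react, and since the anomers of 23 interconvert, the acetate trans to the C1–C10 bond, in which the acetoxy group avoids the quaternary C10 and can lie pseudo-axial (anomeric effect), should predominate, which sets C2.

**Compound list**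

1 | 4-cyclohepten-1-one | O=C1CCC=CCC1 | starting material
2 | dimethyl diazomalonate | COC(=O)C(=[N+]=[N-])C(=O)OC | starting material
3 | dimethyl (1R,7S)-4-oxobicyclo[5.1.0]octane-8,8-dicarboxylate, meso, cis-fused | COC(=O)C1(C(=O)OC)[C@@H]2CCC(=O)CC[C@H]12 | intermediate
4 | dimethyl 4-(trifluoromethylsulfonyloxy)bicyclo[5.1.0]oct-3-ene-8,8-dicarboxylate, cis-fused, enantiomer as in the SMILES | COC(=O)C1(C(=O)OC)[C@@H]2CC=C(OS(=O)(=O)C(F)(F)F)CC[C@H]12 | intermediate
5 | dimethyl 4-methylbicyclo[5.1.0]oct-3-ene-8,8-dicarboxylate, same configuration | COC(=O)C1(C(=O)OC)[C@@H]2CC=C(C)CC[C@H]12 | intermediate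
6 | (4-methylbicyclo[5.1.0]oct-3-ene-8,8-diyl)dimethanol | OCC1(CO)[C@@H]2CC=C(C)CC[C@H]12 | intermediate
7 | 4-methyl-8,8-bis(triethylsilyloxymethyl)bicyclo[5.1.0]oct-3-ene | CC[Si](CC)(CC)OCC1(CO[Si](CC)(CC)CC)[C@@H]2CC=C(C)CC[C@H]12 | intermediate
8 | 3,4-epoxy-4-methyl-8,8-bis(triethylsilyloxymethyl)bicyclo[5.1.0]octane, oxirane oxygen anti to C8 | CC[Si](CC)(CC)OCC1(CO[Si](CC)(CC)CC)[C@@H]2C[C@H]3O[C@@]3(C)CC[C@H]12 | intermediate
9 | 4-methyl-3-(phenylselanyl)-8,8-bis(triethylsilyloxymethyl)bicyclo[5.1.0]octan-4-ol, hydroxyl anti and selenium syn to C8 | CC[Si](CC)(CC)OCC1(CO[Si](CC)(CC)CC)[C@@H]2C[C@H]([Se]c3ccccc3)[C@@](C)(O)CC[C@H]12 | intermediate (not isolated)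
10 | selenoxide of 9 | CC[Si](CC)(CC)OCC1(CO[Si](CC)(CC)CC)[C@@H]2C[C@H]([Se](=O)c3ccccc3)[C@@](C)(O)CC[C@H]12 | intermediate (not isolated)
11 | 4-methyl-8,8-bis(triethylsilyloxymethyl)bicyclo[5.1.0]oct-2-en-4-ol, hydroxyl anti to C8 | CC[Si](CC)(CC)OCC1(CO[Si](CC)(CC)CC)[C@@H]2C=C[C@@](C)(O)CC[C@H]12 | intermediate
12 | triethylsilyl ether of 11 (tris-silyl ether) | CC[Si](CC)(CC)OCC1(CO[Si](CC)(CC)CC)[C@@H]2C=C[C@@](C)(O[Si](CC)(CC)CC)CC[C@H]12 | intermediate
13 | dichlorocyclobutanone, four-membered ring cis-fused to ring B and anti to ring A, C=O carbon on C1, CCl2 carbon on C5 | CC[Si](CC)(CC)OCC1(CO[Si](CC)(CC)CC)[C@@H]2[C@@H]3[C@@H](C(=O)C3(Cl)Cl)[C@@](C)(O[Si](CC)(CC)CC)CC[C@H]12 | intermediate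
14 | cyclobutanone (13 without chlorine) | CC[Si](CC)(CC)OCC1(CO[Si](CC)(CC)CC)[C@@H]2[C@@H]3[C@@H](C(=O)C3)[C@@](C)(O[Si](CC)(CC)CC)CC[C@H]12 | intermediate
15 | trimethylsilyl enol ether of 14 (C2–OSiMe3, C2=C4) | CC[Si](CC)(CC)OCC1(CO[Si](CC)(CC)CC)[C@@H]2[C@@H]3[C@@H](C(O[Si](C)(C)C)=C3)[C@@](C)(O[Si](CC)(CC)CC)CC[C@H]12 | intermediate (not isolated)
16 | 2-(dimethoxymethyl)cyclobutanone, C3 acetal on C4, C4 epimers | CC[Si](CC)(CC)OCC1(CO[Si](CC)(CC)CC)[C@@H]2[C@@H]3[C@@H](C(=O)C3C(OC)OC)[C@@](C)(O[Si](CC)(CC)CC)CC[C@H]12 | intermediate
17 | 2-(dimethoxymethyl)cyclobutanol, epimers at C2 and C4 | CC[Si](CC)(CC)OCC1(CO[Si](CC)(CC)CC)[C@@H]2[C@@H]3[C@@H](C(O)C3C(OC)OC)[C@@](C)(O[Si](CC)(CC)CC)CC[C@H]12 | intermediate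
18 | desilylated 2-formylcyclobutanol (tetraol aldehyde), epimers at C2 and C4 | OCC1(CO)[C@@H]2[C@@H]3[C@@H](C(O)C3C=O)[C@@](C)(O)CC[C@H]12 | intermediate (not isolated)
19 | 1,5-dialdehyde, C2 formyl on C1 and C4H2–C3HO on C5 | OCC1(CO)[C@@H]2[C@@H](CC=O)[C@@H](C=O)[C@@](C)(O)CC[C@H]12 | intermediate (not isolated)
20 | lactol, 2-hydroxy-3,4-dihydro-2H-pyran ring C cis-fused to ring B, triol, both anomers | OCC1(CO)[C@@H]2[C@H]3C=COC(O)[C@H]3[C@@](C)(O)CC[C@H]12 | intermediate
21 | 2-methylene dialdehyde (C15=C4) | OCC1(CO)[C@@H]2[C@@H](C(=C)C=O)[C@@H](C=O)[C@@](C)(O)CC[C@H]12 | intermediate (not isolated)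
22 | oxepane dialdehyde (C13–O–C15 closed), C4 epimers | OC[C@@]12COCC(C=O)[C@@H]([C@@H](C=O)[C@@]3(C)O)[C@@H]1[C@@H]2CC3 | intermediate (not isolated)
23 | 2,12-bis(deacetyl) target, lactol, both anomers | OC[C@@]12COCC3=COC(O)[C@@H]4[C@H]3[C@@H]1[C@@H]2CC[C@]4(C)O | intermediate
24 | target, 2,12-di-O-acetyl-2,3-secoaromadendrane with 13,15-ether bridge and 10-hydroxyl (CNP0250836.3) | CC(=O)OC[C@@]12COCC3=CO[C@H](OC(C)=O)[C@@H]4[C@H]3[C@@H]1[C@@H]2CC[C@]4(C)O | target

**Count and risks**

Total step count: 15. Longest linear sequence: 15 steps (from 1; fully linear).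

Steps most likely to fail:

1. Step 14 (labelled step). The open dialdehyde form is exposed to amine for a long time, so retro-aldol opening of ring B at C10, polymerisation of the enal, or failure of the seven-membered oxa-Michael closure may win. Fallback with known reaction types, which closes ring D before ring C exists: it sets out from cyclobutanone 14 and returns at 23. α-Methylenation of 14 with paraformaldehyde and N-methylanilinium trifluoroacetate (THF, reflux) gives the 2-methylenecyclobutanone F1. HF·pyridine with pyridine (THF, 0 °C) removes the two primary silyl groups to give the diol F2. KN(SiMe3)2 (2 equiv) lets the endo alkoxide add to the strained enone, and Me3SiCl traps the regiodefined enolate as the oxepane silyl enol ether F3. HC(OMe)3 with Me3SiOTf gives the oxepane keto acetal F4 with quaternary C4, and NaBH4 gives the cyclobutanol F5. The conditions of step 13 then unmask the formyl cyclobutanol F6, whose retro-aldol opening gives 22 and hence 23.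

2. Step 9. The cycloaddition may be slow and lose facial or regiochemical control because the silyloxy group on C10 lies on the face the ketene must use, and zinc salts may ionise the tertiary allylic silyl ether. Fallback: a keteniminium [2+2] cycloaddition that needs no zinc and no dechlorination. It sets out from 12 and returns at 14. N,N-dimethylacetamide, Tf2O and 2,4,6-collidine (1,2-dichloroethane, reflux) generate the smaller and more electrophilic keteniminium ion, which should add with the same orientation to give the cyclobutaniminium triflate F7; aqueous NaHCO3 hydrolyses it to 14.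

3. Step 13. While the dialdehyde is open under acid and then base, epimerisation at C1, retro-aldol opening at C10 or internal acetal formation with the free primary alcohols may compete with lactol closure. Fallback: reverse the order of unmasking so that the alkoxide is generated last, under buffered aprotic conditions. It sets out from 17 and returns at 20. t-BuMe2SiOTf with 2,6-lutidine gives the silyl ether F8. AcOH–THF–H2O removes the triethylsilyl groups and the acetal to give the stable silyloxy aldehyde F9. Bu4NF buffered with AcOH (THF, −20 °C) frees the C2 alkoxide, which fragments at once through 18 and 19 to 20.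

Further compounds
F1 | step 14 | 2-methylenecyclobutanone from 14 (C15=C4 exocyclic, tris-silyl ether) | CC[Si](CC)(CC)OCC1(CO[Si](CC)(CC)CC)[C@@H]2[C@@H]3[C@@H](C(=O)C3=C)[C@@](C)(O[Si](CC)(CC)CC)CC[C@H]12
F2 | step 14 | diol of F1 (tertiary silyl ether kept) | OCC1(CO)[C@@H]2[C@@H]3[C@@H](C(=O)C3=C)[C@@](C)(O[Si](CC)(CC)CC)CC[C@H]12
F3 | step 14 | oxepane silyl enol ether (C13–O–C15 closed, C2–OSiMe3, C12–OSiMe3) | C[Si](C)(C)OC[C@@]12COCC3=C(O[Si](C)(C)C)[C@@H]4[C@H]3[C@@H]1[C@@H]2CC[C@]4(C)O[Si](CC)(CC)CC
F4 | step 14 | oxepane keto acetal (quaternary C4 with CH(OMe)2, configuration at C4 fixed by the ring fusion and left open) | C[Si](C)(C)OC[C@@]12COCC3(C(OC)OC)C(=O)[C@@H]4[C@H]3[C@@H]1[C@@H]2CC[C@]4(C)O[Si](CC)(CC)CC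
F5 | step 14 | cyclobutanol of F4 (C2 epimers) | C[Si](C)(C)OC[C@@]12COCC3(C(OC)OC)C(O)[C@@H]4[C@H]3[C@@H]1[C@@H]2CC[C@]4(C)O[Si](CC)(CC)CC
F6 | step 14 | desilylated formyl cyclobutanol with ring D | OC[C@@]12COCC3(C=O)C(O)[C@@H]4[C@H]3[C@@H]1[C@@H]2CC[C@]4(C)O
F7 | step 9 | N,N-dimethylcyclobutaniminium triflate (iminium carbon on C1, CH2 on C5) | CC[Si](CC)(CC)OCC1(CO[Si](CC)(CC)CC)[C@@H]2[C@@H]3[C@@H](C(=[N+](C)C)C3)[C@@](C)(O[Si](CC)(CC)CC)CC[C@H]12.[O-]S(=O)(=O)C(F)(F)F
F8 | step 13 | tert-butyldimethylsilyl ether of 17 (on the C2 carbinol) | CC[Si](CC)(CC)OCC1(CO[Si](CC)(CC)CC)[C@@H]2[C@@H]3[C@@H](C(O[Si](C)(C)C(C)(C)C)C3C(OC)OC)[C@@](C)(O[Si](CC)(CC)CC)CC[C@H]12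
F9 | step 13 | silyloxy aldehyde triol (C2–OSi kept, C3 formyl free) | OCC1(CO)[C@@H]2[C@@H]3[C@@H](C(O[Si](C)(C)C(C)(C)C)C3C=O)[C@@](C)(O)CC[C@H]12
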